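Whatever happens in the flask, the X charged stays accounted for: it stands as X, as G, or as X.L, Q and D together, so what we watch is how the X that leaves divides between G and the rest.

    E ⇌ L, rate k1*(csat - [L]) (k1 = 0.27 /s, csat = 0.66 mM)
    X + L → X.L (k2 = 140 /M/s)
    X → G (k3 = 0.19 /s)
    L → J (k4 = 0.076 /s)
    X.L ⇌ D (K5 = 0.26, k5 = 0.94 /s)
    Q ⇌ X.L, rate k6*(cs6 - [X.L]) while solid is left; crystals form when [X.L] > cs6 (cs6 = 0.12 mM, k6 = 4.3 /s)

X 2.0 mM; E 0.66 mM (held); time 10 s

- what is said of X.L includes Q
- Q is a solid; its amount is given per volume of the solution
- at the start none of L is dissolved
- run time (flask): 10 s

1. the X.L and Q together standing at 10 s, as a percentage of the X charged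
2. concentration of L in solution at 5.0 s, in percent of saturation
3. the change that raises the amount of X.L and Q together at 10 s, in percent of the X charged most ("none" if none brings more than 2 percentage points) (dusk / autumn / winter / noon / none)
4. amount of X.L and Q together at 10 s, in percent of the X charged, after winter

- dusk: doubling the saturation concentration of E, all else as stated
- autumn: doubling the dissolution coefficient of step 6, all else as stated
- winter: doubling the transfer coefficient of step 1, all else as stated
- noon: doubling the solubility in step 6, all else as stated

The loss of X to G and the binding of L to X both consume X, so [X] cancels from the ratio of their rates. We therefore carry the crossover concentration L× = 1.36 mM, the rate constant of the loss over that of binding, which is the dissolved L at which the two take X equally. At a given [L], the share of X that binds (a selectivity) is [L]/([L] + L×).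

In common logarithms, L× lies 0.313 above csat, so L× is twice the saturation value. At [L] equal to csat, that share is 32.7%.

But L starts at nothing. The binding also drains it, with a half-life of 2.5 s as charged, shorter than the 9.1 s of the loss to J. Taking the binding drain at half the charge, L rises at b = 0.486 /s towards 0.367 mM. That puts it at 0.334 mM at 5.0 s, or 50.7% of saturation.

X, however, leaves while L is still rising. Weighted by the X present, the mean L is 0.264 mM, so the share is 16.3%. With 10.3% of X left at 10 s by this estimate, we reckon 14.6% of the charge bound.

Is that all X.L and Q? No. This exceeds the solubility, 6.00% of the charge, so crystals form and D stays near 1.56%. That leaves y at 13.0%.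

The same reckoning gives 18.3% after winter and 24.4% after dusk, which is more.

The forecast says y 11.6% (10.3% to 13%), sat 51% (47% to 55%), yb 16.9% (15% to 18.8%) and best dusk, holding that “Doubling csat roughly doubles L throughout”. Its y is lower than ours.

The flask gives y 11.9%, sat 51.6%, yb 17.1% and best dusk, with gains of 10 percentage points there and 5.2 points for winter; our y stood higher. At 2.61 s the loss to G takes X 5.4 times as fast as binding does. At 10.0 s L stands at 0.441 mM, still below L×, and G holds 76.8% of the X charged.

For the same flask read earlier, at 2.5 s, we reckon a mean L of about 0.154 mM, so L× gives 58.9% of X left and 4.20% bound. Computed, this earlier flask holds X 59.1%, with X.L 3.05% and D 0.679%, together 3.73%.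

The numbers of this flask come from no measurement; no experiment stands behind them.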